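**Assumption:** acerosin has no stereocentre and no stereogenic double bond, so there is no enantiomer to select. The stereocentres that appear on the way (in 16, 19 and 20) are racemic and are erased again.

## Retrosynthetic overview
1. Acerosin comes from C2–C3 dehydrogenation of the corresponding 5,7,3'-trihydroxy-6,8,4'-trimethoxyflavanone.
2. The flavanone (ring C) comes from oxa-Michael closure of the 2',4',6'-trihydroxychalcone once its MOM ethers are removed. The A ring is symmetric, so only one regioisomer can form.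
3. The chalcone comes from a Claisen–Schmidt aldol condensation (Cα–Cβ bond) of the fully substituted A-ring acetophenone with O-MOM-isovanillin.
4. The acetophenone comes from phloroglucinol tris-MOM ether by three successive directed ortho-lithiations. Two are followed by borylation, oxidation and O-methylation. The third is a Weinreb acylation.
5. Ring order: rings A and B are bought as arenes. Ring C is the only ring formed (step 9) and is aromatised last (step 10).

## Route

Step 1
Reactants: 1 phloroglucinol (anhydrous)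
Product: 2 1,3,5-tris(methoxymethoxy)benzene
Conditions: NaH (3.6 equiv), MOMCl (3.6 equiv), THF/DMF, 0 °C → rt
Reagents that add atoms: chloromethyl methyl ether (MOMCl), COCCl
Why: Williamson-type O-alkylation works here because the hard electrophile MOMCl attacks the phenoxide oxygens rather than carbon, and the MOM ethers are stable to base and BuLi and direct later lithiation.

Step 2
Reactants: 2 1,3,5-tris(methoxymethoxy)benzene
Product: 5 2,4,6-tris(methoxymethoxy)phenol, via aryllithium 3 (not isolated), via lithium aryltrimethoxyborate 4 (not isolated)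
Conditions: n-BuLi (1.1 equiv), THF, 0 °C, 1 h; B(OMe)3 (1.5 equiv), −78 °C → rt; 30% aq H2O2, 0 °C → rt; Na2S2O3 work-up
Reagents that add atoms: hydrogen peroxide, OO (the new O); n-butyllithium, [Li]CCCC (Li of 3 and 4); trimethyl borate, COB(OC)OC (B(OMe)3 unit of 4)
Why: Directed ortho-metalation occurs between two OMOM groups (all three C–H are equivalent), and borylation followed by hydroperoxide oxidation (1,2-aryl shift from B to O) gives the phenol faster than protodeboronation can compete.

Step 3
Reactants: 5 2,4,6-tris(methoxymethoxy)phenol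
Product: 6 2-methoxy-1,3,5-tris(methoxymethoxy)benzene
Conditions: MeI (1.5 equiv), K2CO3 (2 equiv), DMF, rt, under N2
Reagents that add atoms: iodomethane, CI
Why: Williamson ether synthesis (SN2) on the only free phenol, done promptly because 5 is electron-rich and air-sensitive.

Step 4
Reactants: 6 2-methoxy-1,3,5-tris(methoxymethoxy)benzene
Product: 9 3-methoxy-2,4,6-tris(methoxymethoxy)phenol, via aryllithium 7 (not isolated), via lithium aryltrimethoxyborate 8 (not isolated)
Conditions: n-BuLi (1.1 equiv), THF, 0 °C, 1 h; B(OMe)3 (1.5 equiv), −78 °C → rt; 30% aq H2O2, 0 °C → rt; Na2S2O3 work-up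
Reagents that add atoms: hydrogen peroxide, OO (the new O); n-butyllithium, [Li]CCCC (Li of 7 and 8); trimethyl borate, COB(OC)OC (B(OMe)3 unit of 8)
Why: This is a second directed ortho-metalation, borylation and boronate oxidation, and the two remaining ring C–H are mirror-equivalent and each flanked by two OMOM groups, so only one product is possible.

Step 5
Reactants: 9 3-methoxy-2,4,6-tris(methoxymethoxy)phenol
Product: 10 2,4-dimethoxy-1,3,5-tris(methoxymethoxy)benzene
Conditions: MeI (1.5 equiv), K2CO3 (2 equiv), DMF, rt, under N2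
Reagents that add atoms: iodomethane, CI
Why: Williamson ether synthesis on the single free OH fixes the final OMOM/OMe/OMOM/OMe/OMOM pattern, so every OMe is a target OMe and every OMOM is a target OH.

Step 6
Reactants: 10 2,4-dimethoxy-1,3,5-tris(methoxymethoxy)benzene
Product: 13 1-[3,5-dimethoxy-2,4,6-tris(methoxymethoxy)phenyl]ethan-1-one, via aryllithium 11 (not isolated), via lithium hemiaminal alkoxide 12 (not isolated)
Conditions: n-BuLi (1.1 equiv), THF, 0 °C, 1 h; MeC(O)N(OMe)Me (1.5 equiv), −78 °C → 0 °C; H2O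
Reagents that add atoms: N-methoxy-N-methylacetamide, CC(=O)N(C)OC (acetyl group); n-butyllithium, [Li]CCCC (Li of 11 and 12)
Why: Directed ortho-metalation takes the last ring C–H, and in the Weinreb ketone synthesis the chelated adduct 12 survives until the quench, so no tertiary alcohol forms.

Step 7
Reactants: 14 isovanillin (3-hydroxy-4-methoxybenzaldehyde)
Product: 15 4-methoxy-3-(methoxymethoxy)benzaldehyde
Conditions: MOMCl (1.3 equiv), K2CO3 (2 equiv), acetone, rt
Reagents that add atoms: chloromethyl methyl ether (MOMCl), COCCl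
Why: Williamson-type MOM protection removes the acidic phenol, whose phenoxide would deactivate the aldehyde in the base-mediated condensation.

Step 8
Reactants: 13 1-[3,5-dimethoxy-2,4,6-tris(methoxymethoxy)phenyl]ethan-1-one; 15 4-methoxy-3-(methoxymethoxy)benzaldehyde
Product: 17 (E)-1-[3,5-dimethoxy-2,4,6-tris(methoxymethoxy)phenyl]-3-[4-methoxy-3-(methoxymethoxy)phenyl]prop-2-en-1-one, via aldol adduct 16 (not isolated)
Conditions: KOH (50% aq, excess), EtOH, rt → 40 °C, 24–48 h
Reagents that add atoms: none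
Why: In this Claisen–Schmidt crossed aldol condensation only 13 can enolise and only 15 is a reactive acceptor, and E1cB loss of water from racemic 16 removes its stereocentre and gives the thermodynamic E-enone.

Step 9
Reactants: 17 MOM-protected chalcone
Product: 19 (±)-5,7-dihydroxy-2-(3-hydroxy-4-methoxyphenyl)-6,8-dimethoxychroman-4-one, via tetrahydroxychalcone 18 (not isolated)
Conditions: HCl (1.25 M in MeOH), reflux, 2–3 h
Reagents that add atoms: none
Why: Acid-catalysed acetal exchange removes all four MOM groups and the 2',6'-dihydroxychalcone closes by 6-endo intramolecular oxa-Michael addition; the two ortho OH groups are equivalent, so one flavanone forms, and its C2 stereocentre is racemic and is erased in step 10.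

Step 10
Reactants: 19 (±)-5,7-dihydroxy-2-(3-hydroxy-4-methoxyphenyl)-6,8-dimethoxychroman-4-one
Product: 21 acerosin (5,7,3'-trihydroxy-6,8,4'-trimethoxyflavone), via 3-iodoflavanone 20 (not isolated)
Conditions: I2 (1.1 equiv), pyridine, 95 °C, 6–10 h; pour into cold dilute HCl/Na2S2O3
Reagents that add atoms: iodine, II (iodine atom only in 20; none remains in 21)
Why: This is iodine–pyridine dehydrogenation (α-iodination then dehydroiodination), the method used for hesperetin → diosmetin with the same B ring; ring A has no free C–H to iodinate, and any residual chalcone 18 recloses in hot pyridine and is also carried to 21.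

## Compound list
1 | phloroglucinol (benzene-1,3,5-triol) | Oc1cc(O)cc(O)c1 | starting material
2 | 1,3,5-tris(methoxymethoxy)benzene | COCOc1cc(OCOC)cc(OCOC)c1 | intermediate
3 | [2,4,6-tris(methoxymethoxy)phenyl]lithium | [Li]c1c(OCOC)cc(OCOC)cc1OCOC | intermediate (not isolated)
4 | lithium trimethoxy[2,4,6-tris(methoxymethoxy)phenyl]borate | [Li+].CO[B-](OC)(OC)c1c(OCOC)cc(OCOC)cc1OCOC | intermediate (not isolated)
5 | 2,4,6-tris(methoxymethoxy)phenol | Oc1c(OCOC)cc(OCOC)cc1OCOC | intermediate
6 | 2-methoxy-1,3,5-tris(methoxymethoxy)benzene | COc1c(OCOC)cc(OCOC)cc1OCOC | intermediate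
7 | [3-methoxy-2,4,6-tris(methoxymethoxy)phenyl]lithium | [Li]c1c(OCOC)cc(OCOC)c(OC)c1OCOC | intermediate (not isolated)
8 | lithium trimethoxy[3-methoxy-2,4,6-tris(methoxymethoxy)phenyl]borate | [Li+].CO[B-](OC)(OC)c1c(OCOC)cc(OCOC)c(OC)c1OCOC | intermediate (not isolated)
9 | 3-methoxy-2,4,6-tris(methoxymethoxy)phenol | Oc1c(OCOC)cc(OCOC)c(OC)c1OCOC | intermediate
10 | 2,4-dimethoxy-1,3,5-tris(methoxymethoxy)benzene | COc1c(OCOC)cc(OCOC)c(OC)c1OCOC | intermediate
11 | [3,5-dimethoxy-2,4,6-tris(methoxymethoxy)phenyl]lithium | [Li]c1c(OCOC)c(OC)c(OCOC)c(OC)c1OCOC | intermediate (not isolated)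
12 | lithium 1-[3,5-dimethoxy-2,4,6-tris(methoxymethoxy)phenyl]-1-[methoxy(methyl)amino]ethan-1-olate (racemic) | [Li+].CON(C)C(C)([O-])c1c(OCOC)c(OC)c(OCOC)c(OC)c1OCOC | intermediate (not isolated)
13 | 1-[3,5-dimethoxy-2,4,6-tris(methoxymethoxy)phenyl]ethan-1-one | CC(=O)c1c(OCOC)c(OC)c(OCOC)c(OC)c1OCOC | intermediate
14 | isovanillin (3-hydroxy-4-methoxybenzaldehyde) | COc1ccc(C=O)cc1O | starting material
15 | 4-methoxy-3-(methoxymethoxy)benzaldehyde | COCOc1cc(C=O)ccc1OC | intermediate
16 | 1-[3,5-dimethoxy-2,4,6-tris(methoxymethoxy)phenyl]-3-hydroxy-3-[4-methoxy-3-(methoxymethoxy)phenyl]propan-1-one (racemic) | COCOc1cc(C(O)CC(=O)c2c(OCOC)c(OC)c(OCOC)c(OC)c2OCOC)ccc1OC | intermediate (not isolated)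
17 | (E)-1-[3,5-dimethoxy-2,4,6-tris(methoxymethoxy)phenyl]-3-[4-methoxy-3-(methoxymethoxy)phenyl]prop-2-en-1-one | COCOc1cc(/C=C/C(=O)c2c(OCOC)c(OC)c(OCOC)c(OC)c2OCOC)ccc1OC | intermediate
18 | (E)-3-(3-hydroxy-4-methoxyphenyl)-1-(2,4,6-trihydroxy-3,5-dimethoxyphenyl)prop-2-en-1-one | COc1ccc(/C=C/C(=O)c2c(O)c(OC)c(O)c(OC)c2O)cc1O | intermediate (not isolated)
19 | (±)-5,7-dihydroxy-2-(3-hydroxy-4-methoxyphenyl)-6,8-dimethoxychroman-4-one (racemic) | COc1ccc(C2CC(=O)c3c(O)c(OC)c(O)c(OC)c3O2)cc1O | intermediate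
20 | 5,7-dihydroxy-2-(3-hydroxy-4-methoxyphenyl)-3-iodo-6,8-dimethoxychroman-4-one (racemic, diastereomer mixture) | COc1ccc(C2Oc3c(OC)c(O)c(OC)c(O)c3C(=O)C2I)cc1O | intermediate (not isolated)
21 | acerosin, 5,7-dihydroxy-2-(3-hydroxy-4-methoxyphenyl)-6,8-dimethoxy-4H-chromen-4-one (achiral) | COc1ccc(-c2cc(=O)c3c(O)c(OC)c(O)c(OC)c3o2)cc1O | target

## Summary
Total step count: 10.
Longest linear sequence: 9 (steps 1–6, then 8–10). Step 7 is the one-step side branch.

## Steps most likely to fail

**Step 6.** The aryllithium 11 is flanked on both sides and may act as a base toward the acetyl CH3 of the Weinreb amide, which simply returns 10. The fallback sets out from 10 and comes back at 13. Compound 10 is lithiated as before to 11 but trapped with non-enolisable DMF to give 3,5-dimethoxy-2,4,6-tris(methoxymethoxy)benzaldehyde F1. MeMgBr (THF, 0 °C) adds to the aldehyde to give racemic 1-[3,5-dimethoxy-2,4,6-tris(methoxymethoxy)phenyl]ethan-1-ol F2. NaHCO3-buffered Dess–Martin oxidation in CH2Cl2 then delivers 13.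

**Step 8.** The carbonyl of 13 is twisted and hindered, so the hydroxide-mediated condensation may stall. The fallback sets out from 13 and 15 and comes back at 21, bypassing 17 and 19.
- Aldehyde 15 is oxidised under Pinnick conditions (NaClO2, NaH2PO4, 2-methyl-2-butene, t-BuOH/H2O) to 4-methoxy-3-(methoxymethoxy)benzoic acid F3.
- CDI in THF activates it as (1H-imidazol-1-yl)[4-methoxy-3-(methoxymethoxy)phenyl]methanone F4.
- Ketone 13 is deprotonated with LiHMDS (2.2 equiv, THF, −78 °C) and C-acylated by F4 in a crossed Claisen condensation. This gives 1-[3,5-dimethoxy-2,4,6-tris(methoxymethoxy)phenyl]-3-[4-methoxy-3-(methoxymethoxy)phenyl]propane-1,3-dione F5.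
- Refluxing HCl/MeOH removes the MOM groups to give 3-(3-hydroxy-4-methoxyphenyl)-1-(2,4,6-trihydroxy-3,5-dimethoxyphenyl)propane-1,3-dione F6, which cyclodehydrates in the same pot to 21.

**Step 10.** Dehydrogenation of the unprotected polyphenol may be incomplete, or the B ring may be iodinated. The fallback sets out from 19 and comes back at 21. Ac2O/pyridine at rt gives (±)-5,7-diacetoxy-2-(3-acetoxy-4-methoxyphenyl)-6,8-dimethoxychroman-4-one F7. DDQ in refluxing dioxane removes the C2/C3 hydrogens by hydride abstraction to give 5,7-diacetoxy-2-(3-acetoxy-4-methoxyphenyl)-6,8-dimethoxy-4H-chromen-4-one F8. Catalytic K2CO3 in MeOH at rt then cleaves the three acetates to 21.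

## Further compounds
F1 | step 6 | 3,5-dimethoxy-2,4,6-tris(methoxymethoxy)benzaldehyde | O=Cc1c(OCOC)c(OC)c(OCOC)c(OC)c1OCOC
F2 | step 6 | 1-[3,5-dimethoxy-2,4,6-tris(methoxymethoxy)phenyl]ethan-1-ol (racemic) | CC(O)c1c(OCOC)c(OC)c(OCOC)c(OC)c1OCOC
F3 | step 8 | 4-methoxy-3-(methoxymethoxy)benzoic acid | COCOc1cc(C(=O)O)ccc1OC
F4 | step 8 | (1H-imidazol-1-yl)[4-methoxy-3-(methoxymethoxy)phenyl]methanone | COCOc1cc(C(=O)n2ccnc2)ccc1OC
F5 | step 8 | 1-[3,5-dimethoxy-2,4,6-tris(methoxymethoxy)phenyl]-3-[4-methoxy-3-(methoxymethoxy)phenyl]propane-1,3-dione | COCOc1cc(C(=O)CC(=O)c2c(OCOC)c(OC)c(OCOC)c(OC)c2OCOC)ccc1OC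
F6 | step 8 | 3-(3-hydroxy-4-methoxyphenyl)-1-(2,4,6-trihydroxy-3,5-dimethoxyphenyl)propane-1,3-dione | COc1ccc(C(=O)CC(=O)c2c(O)c(OC)c(O)c(OC)c2O)cc1O
F7 | step 10 | (±)-5,7-diacetoxy-2-(3-acetoxy-4-methoxyphenyl)-6,8-dimethoxychroman-4-one (racemic) | COc1ccc(C2CC(=O)c3c(OC(C)=O)c(OC)c(OC(C)=O)c(OC)c3O2)cc1OC(C)=O
F8 | step 10 | 5,7-diacetoxy-2-(3-acetoxy-4-methoxyphenyl)-6,8-dimethoxy-4H-chromen-4-one | COc1ccc(-c2cc(=O)c3c(OC(C)=O)c(OC)c(OC(C)=O)c(OC)c3o2)cc1OC(C)=O
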